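**Plan**

1. Numbering used throughout (elemanolide convention): C10 is the quaternary ring carbon (methyl C14, vinyl C1=C2), C5 the CH carrying C4(=C3H2)–C15H2OH, C6 the CHOH, C7/C8 the lactone fusion (C7–C11(=C13H2)–C12(=O)–O–C8), and C9 the CH–O-acyl carbon.
2. Retrosynthesis: the isobutyrate is removed, then ring bonds C6–C7 and C9–C10 are cut together. The enabling feature is that the cyclohexane holds two homoallylic alcohols head to tail: C6(OH)–C7–C11=C13H2 (the exocyclic methylene of the γ-lactone ring) and C9(O)–C10–C1H=C2H2 (the vinyl group on the quaternary carbon). The carbocycle is therefore a [3+3] union of two formyl-allyl units.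
3. Fragments: 9 (C10–C5–C6) is an E-allylboronate whose C15 hydroxyl hides the C6 aldehyde as a lactol. 16 (C7–C8–C9) is an aldehyde on a pre-formed γ-lactone whose allyl unit is latent as a Morita–Baylis–Hillman acetate.
4. Forward: 9 is made in six steps from but-2-yn-1-ol and 4,4-dimethoxybut-2-enal, and 16 in four steps from (R)-glyceraldehyde acetonide and methyl acrylate. The γ-lactone ring therefore exists first, and a one-flask crossed double allylboration closes the cyclohexane onto it. Silylene masking of the C6/C15 diol, acylation of C9–OH and desilylation finish the route.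
5. Stereochemistry: C8 comes from the chiral pool and C5 from an enantioselective rhodium-catalysed conjugate alkenylation. In the key step C9 is set by Felkin–Anh control from C8, C10 by the E-allylboronate through a chair transition state, C7 by the cis ring fusion and C6 by the ring-fixed allyl geometry.

Key step: step 11

Remark: the Morita–Baylis–Hillman carbinol carbon (in 12–17) and the anomeric carbon (in 7–9, 17, 18) are carried as epimer mixtures and left undefined in the SMILES, because both become sp2 or are ring-opened before 19.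

**Route**

Step 1
Reactants: 1 but-2-yn-1-ol
Product: 2 (2Z)-3-(4,4,5,5-tetramethyl-1,3,2-dioxaborolan-2-yl)but-2-en-1-ol
Conditions: B2pin2, CuCl (5 mol%), PCy3 (6 mol%), NaOt-Bu (10 mol%), MeOH (2 equiv), toluene, 23 °C
Reagents that add atoms: bis(pinacolato)diboron, CC1(C)OB(OC1(C)C)B1OC(C)(C)C(C)(C)O1
Why: Copper-catalysed borylcupration–protonation (formal hydroboration) of a propargylic alcohol should add B and H syn with boron on the carbon remote from the CH2OH group, which fixes methyl and CH2OH cis; no stereocentre is formed.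

Step 2
Reactants: 2 (2Z)-3-(4,4,5,5-tetramethyl-1,3,2-dioxaborolan-2-yl)but-2-en-1-ol; 3 (2E)-4,4-dimethoxybut-2-enal
Product: 4 (3S,4E)-3-(dimethoxymethyl)-6-hydroxy-4-methylhex-4-enal
Conditions: [RhCl(C2H4)2]2 (2.5 mol%), enantiopure 2,5-diphenylbicyclo[2.2.2]octa-2,5-diene ligand (5.5 mol%, the antipode that gives 3S), KOH (0.3 equiv), 1,4-dioxane/H2O 10:1, 30 °C
Reagents that add atoms: none
Why: Rhodium-catalysed asymmetric conjugate addition of an alkenylboronate to the enal (Hayashi–Miyaura reaction), in which the chiral diene ligand favours 1,4- over 1,2-addition and selects the enantioface of the β-carbon, so setting C5, while the alkenyl group is transferred with retention of geometry.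

Step 3
Reactants: 4 (3S,4E)-3-(dimethoxymethyl)-6-hydroxy-4-methylhex-4-enal
Product: 5 (3R,4E)-3-(dimethoxymethyl)-6-hydroxy-4-methyl-2-methylidenehex-4-enal
Conditions: 37% aq. CH2O, pyrrolidine (10 mol%), EtCO2H (10 mol%), i-PrOH, 45 °C
Reagents that add atoms: formaldehyde, C=O
Why: Amine-catalysed Mannich condensation–elimination (organocatalytic α-methylenation of an aldehyde) should turn the α-CH2 into the 1,1-disubstituted alkene; no stereocentre is formed and the C5 descriptor changes from S to R only through the CIP priorities.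

Step 4
Reactants: 5 (3R,4E)-3-(dimethoxymethyl)-6-hydroxy-4-methyl-2-methylidenehex-4-enal
Product: 7 (2E)-3-[(3R)-2-methoxy-4-methylideneoxolan-3-yl]but-2-en-1-ol, via diol 6 (not isolated)
Conditions: NaBH4, CeCl3·7H2O, MeOH, −40 °C; then pyridinium p-toluenesulfonate (to pH 3–4), 23 °C
Reagents that add atoms: none
Why: Luche reduction should give clean 1,2-reduction of the enal, and on acidification the new allylic hydroxyl closes onto the dimethyl acetal by 5-exo transacetalisation (the other hydroxyl cannot reach across the E-alkene), leaving C5 untouched.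

Step 5
Reactants: 7 (2E)-3-[(3R)-2-methoxy-4-methylideneoxolan-3-yl]but-2-en-1-ol
Product: 8 2-{(2E)-3-[(3R)-2-methoxy-4-methylideneoxolan-3-yl]but-2-en-1-yl}-4,4,5,5-tetramethyl-1,3,2-dioxaborolane
Conditions: B2pin2, Pd(MeCN)4(BF4)2 (5 mol%), p-TsOH (5 mol%), DMSO/MeOH 1:1, 40 °C
Reagents that add atoms: bis(pinacolato)diboron, CC1(C)OB(OC1(C)C)B1OC(C)(C)C(C)(C)O1
Why: Palladium-catalysed direct borylation of an allylic alcohol runs through a π-allylpalladium intermediate that takes boron at its unhindered CH2 terminus, and the more stable syn placement of the bulky ring substituent should keep the E geometry; the methyl acetal is degenerate in methanol.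

Step 6
Reactants: 8 2-{(2E)-3-[(3R)-2-methoxy-4-methylideneoxolan-3-yl]but-2-en-1-yl}-4,4,5,5-tetramethyl-1,3,2-dioxaborolane
Product: 9 (3R)-4-methylidene-3-[(2E)-4-(4,4,5,5-tetramethyl-1,3,2-dioxaborolan-2-yl)but-2-en-2-yl]oxolan-2-ol
Conditions: AcOH/THF/H2O 1:4:1, 23 °C; extracted and used at once
Reagents that add atoms: water, O
Why: Mild acid hydrolysis of the 2-methoxytetrahydrofuran acetal should give the lactol, which masks the C6 aldehyde so that it does not react with the allylboronate of the same molecule; the pinacol allylboronate tolerates dilute acetic acid.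

Step 7
Reactants: 10 (4R)-2,2-dimethyl-1,3-dioxolane-4-carbaldehyde; 11 methyl prop-2-enoate
Product: 12 methyl 2-{[(4R)-2,2-dimethyl-1,3-dioxolan-4-yl](hydroxy)methyl}prop-2-enoate
Conditions: DABCO (0.5 equiv), neat 11 (3 equiv), 23 °C
Reagents that add atoms: none
Why: Morita–Baylis–Hillman reaction of the α-alkoxy aldehyde with the acrylate; C8 comes unchanged from D-glyceraldehyde and the new carbinol centre, formed as a mixture, is erased later.

Step 8
Reactants: 12 methyl 2-{[(4R)-2,2-dimethyl-1,3-dioxolan-4-yl](hydroxy)methyl}prop-2-enoate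
Product: 13 methyl 2-{(acetyloxy)[(4R)-2,2-dimethyl-1,3-dioxolan-4-yl]methyl}prop-2-enoate
Conditions: Ac2O, pyridine, DMAP (5 mol%), CH2Cl2, 0 °C
Reagents that add atoms: acetic anhydride, CC(=O)OC(C)=O
Why: Pyridine/DMAP acetylation of the secondary allylic alcohol installs the leaving group that zerovalent palladium will ionise in the key step.

Step 9
Reactants: 13 methyl 2-{(acetyloxy)[(4R)-2,2-dimethyl-1,3-dioxolan-4-yl]methyl}prop-2-enoate
Product: 15 (2R)-2-(hydroxymethyl)-4-methylidene-5-oxooxolan-3-yl acetate, via diol ester 14 (not isolated)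
Conditions: CF3CO2H/H2O 9:1, CH2Cl2, 0 → 23 °C; then toluene, 40 °C (concentration)
Reagents that add atoms: none
Why: Aqueous acid cleaves the acetonide and the freed secondary hydroxyl should lactonise onto the acrylate ester by 5-exo-trig acyl substitution (γ-lactone favoured over the δ-lactone from the primary hydroxyl), with C8 untouched.

Step 10
Reactants: 15 (2R)-2-(hydroxymethyl)-4-methylidene-5-oxooxolan-3-yl acetate
Product: 16 (2S)-2-formyl-4-methylidene-5-oxooxolan-3-yl acetate
Conditions: Dess–Martin periodinane, CH2Cl2, 0 °C; filtered and used at once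
Reagents that add atoms: none
Why: Dess–Martin oxidation of the primary alcohol under non-basic conditions should give the α-acyloxy aldehyde without β-elimination of acetate or epimerisation at C8; because C7 is still sp3, the C8–H is not vinylogously activated by the lactone.

Step 11
Reactants: 9 (3R)-4-methylidene-3-[(2E)-4-(4,4,5,5-tetramethyl-1,3,2-dioxaborolan-2-yl)but-2-en-2-yl]oxolan-2-ol; 16 (2S)-2-formyl-4-methylidene-5-oxooxolan-3-yl acetate
Product: 19 (3aS,4R,5S,6S,7R,7aS)-6-ethenyl-4,7-dihydroxy-5-(3-hydroxyprop-1-en-2-yl)-6-methyl-3-methylidenehexahydro-1-benzofuran-2(3H)-one, via borate adduct 17 (not isolated), via butenolide allylboronate 18 (not isolated)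
Conditions: 9 (1.0 equiv), 16 (1.2 equiv), 4 Å MS, toluene (1 M), 23 → 40 °C; then, same flask, B2pin2 (1.3 equiv), Pd2(dba)3 (2.5 mol%), 50 → 80 °C; aqueous NH4Cl work-up
Reagents that add atoms: none
Why: Proposed new method: the γ,γ-disubstituted E-allylboronate of 9 adds through a closed chair (Zimmerman–Traxler) transition state to the only free aldehyde present (C9 of 16), then zerovalent palladium ionises the allylic acetate, B2pin2 borylates the π-allyl at its CH2 terminus to give the ring-locked 2-acyl allylboronate 18, and on warming this adds intramolecularly to the lactol-derived C6 aldehyde; the closest known reaction types are the allylboration of α-alkoxy aldehydes by γ,γ-disubstituted allylboronates, the palladium-catalysed borylation of Morita–Baylis–Hillman acetates and the lactone-forming allylboration of 2-alkoxycarbonyl allylboronates, merged here into a crossed [3+3] carbocyclisation. The cyclohexane closes by 6-exo-trig attack of the allyl γ-carbon C7 on the C6 aldehyde through a chair–chair (trans-decalin-like) bicyclic transition state. C9 is set by Felkin–Anh (polar) control from C8, the lactone oxygen lying anti to the incoming allyl group (O8/O9 anti in the chain, cis on the ring), and C10 by the E geometry of the boronate (methyl pseudoaxial, C5 chain pseudoequatorial in the chair). C7 is set by the tether, which can reach only the butenolide face that carries the C9 chain (cis ring fusion), and C6 by the ring-fixed geometry of 18 (C8 trans to CH2B), which should give the anti, all-equatorial C5/C6/C7 array. The step needs cross- over self-coupling and the right order of events: within each fragment the nucleophilic and electrophilic carbons are 1,3-related and cannot close a ring, the aldehyde of 9 is masked as a lactol, and 16 gains its nucleophile only after the palladium catalyst is added, when no aldehyde is left next to the C8–H.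

Step 12
Reactants: 19 (3aS,4R,5S,6S,7R,7aS)-6-ethenyl-4,7-dihydroxy-5-(3-hydroxyprop-1-en-2-yl)-6-methyl-3-methylidenehexahydro-1-benzofuran-2(3H)-one
Product: 20 the C6-O/C15-O di-tert-butylsilylene of 19 (seven-membered 1,3-dioxa-2-silepane; C9–OH free)
Conditions: t-Bu2Si(OTf)2 (1.05 equiv), 2,6-lutidine, CH2Cl2 (0.02 M), −20 → 0 °C
Reagents that add atoms: di-tert-butylsilyl bis(trifluoromethanesulfonate), CC(C)(C)[Si](OS(=O)(=O)C(F)(F)F)(OS(=O)(=O)C(F)(F)F)C(C)(C)C
Why: Cyclic silylene formation: the reagent should silylate the primary allylic hydroxyl and then close a seven-membered ring onto the 1,4-related C6 hydroxyl, whereas the C9 hydroxyl lies across the cyclohexane, cannot be bridged and alone stays free.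

Step 13
Reactants: 20 the C6-O/C15-O di-tert-butylsilylene of 19
Product: 21 the C9 2-methylpropanoate of 20
Conditions: (i-PrCO)2O, Et3N, DMAP (20 mol%), CH2Cl2, 23 → 40 °C
Reagents that add atoms: 2-methylpropanoic anhydride, CC(C)C(=O)OC(=O)C(C)C
Why: DMAP-catalysed acyl transfer from the anhydride should acylate the only free hydroxyl, the hindered secondary C9–OH, with retention at C9.

Step 14
Reactants: 21 the C9 2-methylpropanoate of 20
Product: 22 (3aS,4R,5S,6S,7R,7aS)-6-ethenyl-4-hydroxy-5-(3-hydroxyprop-1-en-2-yl)-6-methyl-3-methylidene-2-oxooctahydro-1-benzofuran-7-yl 2-methylpropanoate (target)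
Conditions: HF·pyridine, THF/pyridine, 0 → 23 °C
Reagents that add atoms: none
Why: Fluoride-mediated desilylation cleaves both Si–O bonds of the silylene while the isobutyrate, the α-methylene lactone and the alkenes are inert, which should release the target.

**Compound list**

1 | but-2-yn-1-ol | CC#CCO | starting material
2 | (2Z)-3-(4,4,5,5-tetramethyl-1,3,2-dioxaborolan-2-yl)but-2-en-1-ol | C/C(B1OC(C)(C)C(C)(C)O1)=C\CO | intermediate
3 | (2E)-4,4-dimethoxybut-2-enal | COC(OC)/C=C/C=O | starting material
4 | (3S,4E)-3-(dimethoxymethyl)-6-hydroxy-4-methylhex-4-enal | C/C(=C\CO)[C@H](CC=O)C(OC)OC | intermediate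
5 | (3R,4E)-3-(dimethoxymethyl)-6-hydroxy-4-methyl-2-methylidenehex-4-enal | C/C(=C\CO)[C@H](C(=C)C=O)C(OC)OC | intermediate
6 | (2E,4R)-4-(dimethoxymethyl)-3-methyl-5-methylidenehex-2-ene-1,6-diol (not isolated) | C/C(=C\CO)[C@H](C(=C)CO)C(OC)OC | intermediate
7 | (2E)-3-[(3R)-2-methoxy-4-methylideneoxolan-3-yl]but-2-en-1-ol (anomer mixture) | C/C(=C\CO)[C@@H]1C(=C)COC1OC | intermediate
8 | 2-{(2E)-3-[(3R)-2-methoxy-4-methylideneoxolan-3-yl]but-2-en-1-yl}-4,4,5,5-tetramethyl-1,3,2-dioxaborolane | C/C(=C\CB1OC(C)(C)C(C)(C)O1)[C@@H]2C(=C)COC2OC | intermediate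
9 | (3R)-4-methylidene-3-[(2E)-4-(4,4,5,5-tetramethyl-1,3,2-dioxaborolan-2-yl)but-2-en-2-yl]oxolan-2-ol | C/C(=C\CB1OC(C)(C)C(C)(C)O1)[C@@H]2C(=C)COC2O | intermediate
10 | (4R)-2,2-dimethyl-1,3-dioxolane-4-carbaldehyde | O=C[C@H]1COC(C)(C)O1 | starting material
11 | methyl prop-2-enoate | C=CC(=O)OC | starting material
12 | methyl 2-{[(4R)-2,2-dimethyl-1,3-dioxolan-4-yl](hydroxy)methyl}prop-2-enoate | C=C(C(=O)OC)C(O)[C@H]1COC(C)(C)O1 | intermediate
13 | methyl 2-{(acetyloxy)[(4R)-2,2-dimethyl-1,3-dioxolan-4-yl]methyl}prop-2-enoate | C=C(C(=O)OC)C(OC(C)=O)[C@H]1COC(C)(C)O1 | intermediate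
14 | methyl (4R)-3-(acetyloxy)-4,5-dihydroxy-2-methylidenepentanoate (not isolated) | C=C(C(=O)OC)C(OC(C)=O)[C@H](O)CO | intermediate
15 | (2R)-2-(hydroxymethyl)-4-methylidene-5-oxooxolan-3-yl acetate | OC[C@H]1OC(=O)C(=C)C1OC(C)=O | intermediate
16 | (2S)-2-formyl-4-methylidene-5-oxooxolan-3-yl acetate | O=C[C@H]1OC(=O)C(=C)C1OC(C)=O | intermediate
17 | borate adduct: C9–C10 joined, C9–O–B(pin), C6 lactol and C7 acetate still in place (not isolated) | C=C[C@](C)([C@@H](OB1OC(C)(C)C(C)(C)O1)[C@H]2OC(=O)C(=C)C2OC(C)=O)[C@@H]3C(=C)COC3O | intermediate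
18 | butenolide allylboronate: as 17 but with the acetate replaced by a 3-[(pinacolboryl)methyl]furan-2(5H)-one (not isolated) | C=C[C@](C)([C@@H](OB1OC(C)(C)C(C)(C)O1)[C@H]2OC(=O)C(CB4OC(C)(C)C(C)(C)O4)=C2)[C@@H]3C(=C)COC3O | intermediate
19 | (3aS,4R,5S,6S,7R,7aS)-6-ethenyl-4,7-dihydroxy-5-(3-hydroxyprop-1-en-2-yl)-6-methyl-3-methylidenehexahydro-1-benzofuran-2(3H)-one | C=C[C@@]1(C)[C@H](C(=C)CO)[C@@H](O)[C@@H]2C(=C)C(=O)O[C@@H]2[C@@H]1O | intermediate
20 | C6-O/C15-O di-tert-butylsilylene of 19 | C=C[C@@]1(C)[C@@H]3C(=C)CO[Si](C(C)(C)C)(C(C)(C)C)O[C@H]3[C@@H]2C(=C)C(=O)O[C@@H]2[C@@H]1O | intermediate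
21 | C9 2-methylpropanoate of 20 | C=C[C@@]1(C)[C@@H]3C(=C)CO[Si](C(C)(C)C)(C(C)(C)C)O[C@H]3[C@@H]2C(=C)C(=O)O[C@@H]2[C@@H]1OC(=O)C(C)C | intermediate
22 | (3aS,4R,5S,6S,7R,7aS)-6-ethenyl-4-hydroxy-5-(3-hydroxyprop-1-en-2-yl)-6-methyl-3-methylidene-2-oxooctahydro-1-benzofuran-7-yl 2-methylpropanoate | C=C[C@@]1(C)[C@H](C(=C)CO)[C@@H](O)[C@@H]2C(=C)C(=O)O[C@@H]2[C@@H]1OC(=O)C(C)C | target

**Step count and risks**

Total: 14 steps. Longest linear sequence: 10 steps (steps 1–6, then 11–14).

Steps most likely to fail:

Step 11 (proposed new method). The intermolecular allylboration at the hindered γ,γ-disubstituted terminus may be slow enough for the α-acyloxy aldehyde to eliminate acetate or epimerise. The allylpalladium intermediate may be diverted to O-allylation or elimination, and the thermal ring closure onto the lactol may be sluggish or poorly face-selective. The fallback sets out from 9 and 16 and returns at 19. Only the intermolecular allylboration is run (toluene, 23–40 °C), the borate is hydrolysed on work-up, and the adduct, the hydroxy lactol acetate F1, is isolated. The ring is then closed in a separate, known operation by palladium-catalysed, indium-mediated Barbier-type allylation (Pd(PPh3)4, InI, THF, 23 °C). There zerovalent palladium ionises the acetate and InI reduces the π-allyl to a nucleophilic allylindium, which adds to the lactol aldehyde to give 19.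

Step 2. Competing 1,2-addition to the enal, protodeboronation of the hindered α-substituted alkenylboronate before transmetalation, and erosion of enantioselectivity are the concerns. The fallback sets out from 2 and returns at 4. The boronate 2 is converted with KHF2 (MeOH/H2O) into potassium [(2Z)-4-hydroxybut-2-en-2-yl]trifluoroborate F2. This is added to enal 3 under iminium catalysis by a chiral imidazolidinone salt (with HF as fluoride acceptor, DME, −20 °C), a known organocatalytic conjugate alkenylation that cannot give 1,2-addition.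

Step 3. Under amine catalysis the product enal can form a dienamine through its doubly allylic C5–H. That would move the skipped alkenes into conjugation and racemise C5. The fallback sets out from 4 and returns at 6, which is closed to 7 with acid as in step 4. Aldehyde 4 is converted by N-heterocyclic-carbene-catalysed oxidative esterification (triazolium precatalyst, DBU, MeOH, 3,3',5,5'-tetra-tert-butyldiphenoquinone) into methyl (3S,4E)-3-(dimethoxymethyl)-6-hydroxy-4-methylhex-4-enoate F3. Its dianion (LiN(i-Pr)2, 2.2 equiv, THF, −78 °C) is trapped with Eschenmoser's salt to give the Mannich base, methyl (3S,4E)-3-(dimethoxymethyl)-2-[(dimethylamino)methyl]-6-hydroxy-4-methylhex-4-enoate F4. Quaternisation with MeI and elimination with DBU give methyl (3R,4E)-3-(dimethoxymethyl)-6-hydroxy-4-methyl-2-methylidenehex-4-enoate F5. Reduction with i-Bu2AlH (CH2Cl2, −78 °C) gives diol 6 without any amine-catalysed step.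

Further compounds
F1 | step 11 | hydroxy lactol acetate: the C9–C10 adduct of 9 and 16 with free C9–OH, C6 lactol and C7 acetate | C=C[C@](C)([C@@H](O)[C@H]1OC(=O)C(=C)C1OC(C)=O)[C@@H]2C(=C)COC2O
F2 | step 2 | potassium [(2Z)-4-hydroxybut-2-en-2-yl]trifluoroborate | C/C(=C\CO)[B-](F)(F)F.[K+]
F3 | step 3 | methyl (3S,4E)-3-(dimethoxymethyl)-6-hydroxy-4-methylhex-4-enoate | C/C(=C\CO)[C@H](CC(=O)OC)C(OC)OC
F4 | step 3 | methyl (3S,4E)-3-(dimethoxymethyl)-2-[(dimethylamino)methyl]-6-hydroxy-4-methylhex-4-enoate | C/C(=C\CO)[C@H](C(CN(C)C)C(=O)OC)C(OC)OC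
F5 | step 3 | methyl (3R,4E)-3-(dimethoxymethyl)-6-hydroxy-4-methyl-2-methylidenehex-4-enoate | C/C(=C\CO)[C@H](C(=C)C(=O)OC)C(OC)OC
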